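**Plan**

1. Numbering: C1 is the ester carbonyl and C20 is CHBr. The retrosynthesis cuts C10–C11 (alkynyl–alkenyl bond), takes C9≡C10 back to a C9 carbinol, then cuts the ring bond O–C8 and C6–C7. The C11–C20 arm is cut at C18–C19.
2. Enabling feature: the oxolane (O, C5, C6, C7, C8) is 2,5-trans and C8 carries a single exocyclic carbon, C9. This pattern results when a C5 hydroxyl closes onto the inner carbon of a terminal C8=C9 alkene while C9 takes up oxygen.
3. Forward: hex-5-enoic acid is esterified, epoxidised, resolved and opened with allylmagnesium bromide to the C1–C9 alkenol. Cobalt/O2 cyclisation makes the only ring. Ester exchange, oxidation and one-carbon alkynylation give the C1–C10 alkyne.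
4. Acetylene and IBr give (E)-1-bromo-2-iodoethene. Octa-1,7-diyne is hydrozirconated and coupled with it, then hydrozirconated again and iodinated. The two halves are joined last at C10–C11.
5. Stereochemistry: C5 (R) comes from hydrolytic kinetic resolution. C8 (S) is relayed from C5 in the trans-selective closure. The E alkenes come from syn hydrozirconation (C11=C12, C17=C18) and anti addition of IBr (C19=C20), and stereoretentive palladium couplings keep them.
6. The carboxyl group travels as its tert-butyl ester until O5 is locked in the ring, because a methyl 5-hydroxy ester would invite allyl Grignard attack and δ-lactonisation. It becomes the methyl ester directly afterwards.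

Key step: step 5

Assumption: (E)-1-bromo-2-iodoethene is treated as not purchasable and is made in step 9. Co(modp)2 (modp = 1-morpholinocarbamoyl-4,4-dimethylpentane-1,3-dionate), (R,R)-(salen)Co(OAc) (salen = N,N'-bis(3,5-di-tert-butylsalicylidene)cyclohexane-1,2-diaminate) and Cp2ZrHCl (Cp = cyclopentadienyl) are treated as commercial.

**Step 1**
Reactants: 1 hex-5-enoic acid
Product: 2 tert-butyl hex-5-enoate
Conditions: Cl3CC(=NH)Ot-Bu, BF3·OEt2 (cat.), CH2Cl2–cyclohexane, rt
Reagents that add atoms: tert-butyl 2,2,2-trichloroacetimidate, CC(C)(C)OC(=N)C(Cl)(Cl)Cl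
Why: Acid-catalysed O-alkylation of a carboxylic acid by a trichloroacetimidate (tert-butyl cation transfer) leaves the terminal alkene alone and installs a bulky ester that should resist the Grignard reagent of step 4 and δ-lactonisation of alcohol 7.

**Step 2**
Reactants: 2 tert-butyl hex-5-enoate
Product: 3 tert-butyl 4-(oxiran-2-yl)butanoate (racemic)
Conditions: mCPBA, CH2Cl2, 0 °C → rt
Reagents that add atoms: 3-chloroperoxybenzoic acid, OOC(=O)c1cccc(Cl)c1
Why: Prilezhaev epoxidation of the only alkene is concerted and tolerates the ester, and no facial control is sought because the racemate is resolved in step 3.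

**Step 3**
Reactants: 3 tert-butyl 4-(oxiran-2-yl)butanoate (racemic)
Product: 4 tert-butyl 4-[(2R)-oxiran-2-yl]butanoate
Conditions: (R,R)-(salen)Co(OAc) (0.5 mol %), H2O (0.55 equiv), THF, 0 °C → rt
Reagents that add atoms: none
Why: In this hydrolytic kinetic resolution of a terminal epoxide the trivalent cobalt salen complex activates epoxide and water cooperatively and the (R,R) catalyst hydrolyses the (S)-epoxide much faster, so the (R)-epoxide that fixes C5 should remain and be separable from the polar diol.

**Step 4**
Reactants: 4 tert-butyl 4-[(2R)-oxiran-2-yl]butanoate; 5 allylmagnesium bromide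
Product: 7 tert-butyl (5R)-5-hydroxynon-8-enoate, via bromomagnesium alkoxide 6 (not isolated)
Conditions: 5 (slow addition), CuI (10 mol %), THF, −78 → −30 °C; then sat. aq NH4Cl
Reagents that add atoms: none
Why: Copper-catalysed SN2 opening of a terminal epoxide by a Grignard reagent occurs at the unhindered C6, so the C5–O bond keeps its R configuration, while slow cold addition keeps free allylmagnesium bromide scarce and the tert-butyl ester should neither add the reagent nor acylate alkoxide 6.

**Step 5**
Reactants: 7 tert-butyl (5R)-5-hydroxynon-8-enoate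
Product: 9 tert-butyl 4-[(2R,5S)-5-(hydroxymethyl)oxolan-2-yl]butanoate, via C9 hydroperoxide 8 (not isolated)
Conditions: Co(modp)2 (10–20 mol %), O2 (1 atm), t-BuOOH (10 mol %, initiator), 4 Å MS, i-PrOH, 50–55 °C
Reagents that add atoms: dioxygen, O=O
Why: O2, started by t-BuOOH, raises Co(modp)2 from divalent to trivalent cobalt, which binds the C5 hydroxyl as an alkoxide and passes its oxygen to the inner alkene carbon C8; the C9 radical (or alkylcobalt) left behind is caught by O2 as hydroperoxide 8, which i-PrOH and the cobalt reduce in the flask to the primary alcohol. The closest known reaction type is the Mukaiyama aerobic oxidative cyclisation of pent-4-en-1-ols to trans-2-(hydroxymethyl)oxolanes. The one ring formed (O, C5, C6, C7, C8) closes 5-exo-trig through the new O–C8 bond. The new stereocentre C8 (S) is governed by C5 (R): in the chair-like transition state the C1–C4 chain sits pseudo-equatorial, so the C5 and C8 substituents end up on opposite ring faces, a bias that is typically very strong for this cobalt closure. The step needs 5-exo over 6-endo regioselectivity, trans over cis diastereoselectivity and no reaction elsewhere; the monosubstituted alkene and the secondary bis-homoallylic carbinol secure the first two, no second alkene or free hydroxyl is present, and the tert-butyl ester is inert to the radical conditions and should not lactonise at 55 °C.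

**Step 6**
Reactants: 9 tert-butyl 4-[(2R,5S)-5-(hydroxymethyl)oxolan-2-yl]butanoate
Product: 11 methyl 4-[(2R,5S)-5-(hydroxymethyl)oxolan-2-yl]butanoate, via free carboxylic acid 10 (not isolated)
Conditions: H2SO4 (cat.), MeOH, reflux
Reagents that add atoms: methanol, CO
Why: Acidolysis of the tert-butyl ester (loss of isobutene) followed by Fischer esterification in methanol touches no stereocentre, and with O5 now an ether oxygen the methyl ester can no longer lactonise.

**Step 7**
Reactants: 11 methyl 4-[(2R,5S)-5-(hydroxymethyl)oxolan-2-yl]butanoate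
Product: 12 methyl 4-[(2R,5S)-5-formyloxolan-2-yl]butanoate
Conditions: Dess–Martin periodinane, CH2Cl2, 0 °C → rt; used at once
Reagents that add atoms: none
Why: Dess–Martin oxidation of a primary alcohol stops at the aldehyde under nearly neutral, water-free conditions, which protects the epimerisable C8 centre next to the new carbonyl.

**Step 8**
Reactants: 12 methyl 4-[(2R,5S)-5-formyloxolan-2-yl]butanoate
Product: 13 methyl 4-[(2R,5S)-5-ethynyloxolan-2-yl]butanoate
Conditions: MeC(O)C(N2)P(O)(OMe)2, K2CO3, MeOH, 0 °C → rt
Reagents that add atoms: dimethyl (1-diazo-2-oxopropyl)phosphonate, CC(=O)C(=[N+]=[N-])P(=O)(OC)OC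
Why: In the Ohira–Bestmann form of the Seyferth–Gilbert homologation the diazomethylphosphonate anion adds to the aldehyde and loss of phosphate and N2 with a 1,2-shift gives the alkyne (C10 from the diazo carbon); the weak base is the usual choice for α-alkoxy aldehydes so C8 should hold, and K2CO3/MeOH can only exchange a methyl ester for itself.

**Step 9**
Reactants: 14 acetylene
Product: 15 (E)-1-bromo-2-iodoethene
Conditions: IBr, 48 % aq HBr, 0 °C, C2H2 bubbled through
Reagents that add atoms: iodine monobromide, BrI
Why: Electrophilic anti addition of IBr to acetylene through a bridged iodonium ion places Br and I trans, giving the E dihaloethene that becomes C19=C20.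

**Step 10**
Reactants: 16 octa-1,7-diyne; 15 (E)-1-bromo-2-iodoethene
Product: 18 (1E,3E)-1-bromodeca-1,3-dien-9-yne, via alkenylzirconocene chloride 17 (not isolated)
Conditions: 16 (3 equiv), Cp2ZrHCl (1 equiv), THF, 0 °C → rt; then 15 (1 equiv), Pd(PPh3)4 (5 mol %), ZnBr2 (20 mol %), 0 °C → rt, dark
Reagents that add atoms: none
Why: Syn hydrozirconation with Zr at the terminus is followed by a Negishi alkenyl–alkenyl coupling with zinc co-catalysis in which zerovalent palladium inserts into the weaker C–I bond of 15 and both partners keep their geometry, so the E,E-bromodiene should result, while an excess of the volatile diyne favours reaction at one terminus only.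

**Step 11**
Reactants: 18 (1E,3E)-1-bromodeca-1,3-dien-9-yne
Product: 20 (1E,3E,9E)-1-bromo-10-iododeca-1,3,9-triene, via bromotrienylzirconocene chloride 19 (not isolated)
Conditions: Cp2ZrHCl (1.05 equiv), THF, 0 °C → rt, dark; then I2, THF, −78 → 0 °C
Reagents that add atoms: iodine, II
Why: In this hydrozirconation–iodinolysis a terminal alkyne takes up Cp2ZrHCl far faster than a disubstituted, halogen-bearing alkene, and syn addition followed by C–Zr cleavage with retention fixes the E geometry of C11=C12.

**Step 12**
Reactants: 13 methyl 4-[(2R,5S)-5-ethynyloxolan-2-yl]butanoate; 20 (1E,3E,9E)-1-bromo-10-iododeca-1,3,9-triene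
Product: 21 methyl 4-[(2R,5S)-5-[(3E,9E,11E)-12-bromododeca-3,9,11-trien-1-yn-1-yl]oxolan-2-yl]butanoate
Conditions: Pd(PPh3)4 (5 mol %), CuI (10 mol %), Et3N, THF, degassed, 0 °C → rt, dark; 20 in slight excess
Reagents that add atoms: none
Why: In this Sonogashira coupling zerovalent palladium adds to the alkenyl C–I bond well before the dienyl C–Br bond at or below room temperature, the alkene geometry is retained, and the ester, oxolane and both stereocentres are spectators.

**Compound list**

| No. | Name | SMILES | Role |
|---|---|---|---|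
| 1 | hex-5-enoic acid | OC(=O)CCCC=C | starting material |
| 2 | tert-butyl hex-5-enoate | CC(C)(C)OC(=O)CCCC=C | intermediate |
| 3 | tert-butyl 4-(oxiran-2-yl)butanoate (racemic) | CC(C)(C)OC(=O)CCCC1CO1 | intermediate |
| 4 | tert-butyl 4-[(2R)-oxiran-2-yl]butanoate | CC(C)(C)OC(=O)CCC[C@@H]1CO1 | intermediate |
| 5 | allylmagnesium bromide | C=CC[Mg]Br | starting material |
| 6 | bromomagnesium alkoxide of tert-butyl (5R)-5-hydroxynon-8-enoate | CC(C)(C)OC(=O)CCC[C@@H](O[Mg]Br)CCC=C | intermediate |
| 7 | tert-butyl (5R)-5-hydroxynon-8-enoate | CC(C)(C)OC(=O)CCC[C@@H](O)CCC=C | intermediate |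
| 8 | tert-butyl 4-[(2R,5S)-5-(hydroperoxymethyl)oxolan-2-yl]butanoate | CC(C)(C)OC(=O)CCC[C@@H]1CC[C@@H](COO)O1 | intermediate |
| 9 | tert-butyl 4-[(2R,5S)-5-(hydroxymethyl)oxolan-2-yl]butanoate | CC(C)(C)OC(=O)CCC[C@@H]1CC[C@@H](CO)O1 | intermediate |
| 10 | 4-[(2R,5S)-5-(hydroxymethyl)oxolan-2-yl]butanoic acid | OC(=O)CCC[C@@H]1CC[C@@H](CO)O1 | intermediate |
| 11 | methyl 4-[(2R,5S)-5-(hydroxymethyl)oxolan-2-yl]butanoate | COC(=O)CCC[C@@H]1CC[C@@H](CO)O1 | intermediate |
| 12 | methyl 4-[(2R,5S)-5-formyloxolan-2-yl]butanoate | COC(=O)CCC[C@@H]1CC[C@@H](C=O)O1 | intermediate |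
| 13 | methyl 4-[(2R,5S)-5-ethynyloxolan-2-yl]butanoate | COC(=O)CCC[C@@H]1CC[C@@H](C#C)O1 | intermediate |
| 14 | acetylene | C#C | starting material |
| 15 | (E)-1-bromo-2-iodoethene | Br/C=C/I | intermediate |
| 16 | octa-1,7-diyne | C#CCCCCC#C | starting material |
| 17 | chloro[(1E)-oct-1-en-7-yn-1-yl]zirconocene | C#CCCCC/C=C/[Zr](Cl)(C1C=CC=C1)C1C=CC=C1 | intermediate |
| 18 | (1E,3E)-1-bromodeca-1,3-dien-9-yne | Br/C=C/C=C/CCCCC#C | intermediate |
| 19 | [(1E,7E,9E)-10-bromodeca-1,7,9-trien-1-yl]chlorozirconocene | Br/C=C/C=C/CCCC/C=C/[Zr](Cl)(C1C=CC=C1)C1C=CC=C1 | intermediate |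
| 20 | (1E,3E,9E)-1-bromo-10-iododeca-1,3,9-triene | Br/C=C/C=C/CCCC/C=C/I | intermediate |
| 21 | methyl 4-[(2R,5S)-5-[(3E,9E,11E)-12-bromododeca-3,9,11-trien-1-yn-1-yl]oxolan-2-yl]butanoate | COC(=O)CCC[C@@H]1CC[C@@H](C#C/C=C/CCCC/C=C/C=C/Br)O1 | target |

Total step count: 12.
Longest linear sequence: 9 (steps 1–8 and 12). The side-chain branch runs through steps 9–11.

**Steps most likely to fail**

**Step 10.**
- Hydrozirconation of the symmetrical diyne may spread over both termini.
- The hydrocarbon-like products of single and double reaction may resist separation.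
- The free alkyne C–H may interfere during the palladium stage.

The fallback sets out from 15 and replaces the diyne by an unsymmetrical, polar partner. Commercial hept-6-yn-1-ol (C#CCCCCCO) is treated with two equivalents of Cp2ZrHCl to give the O,C-bis(zirconocene) derivative of (E)-hept-6-en-1-ol F1. This is coupled with 15 under Pd(PPh3)4/ZnBr2 to give (6E,8E)-9-bromonona-6,8-dien-1-ol F2, whose hydroxyl group makes purification simple. Dess–Martin oxidation gives (6E,8E)-9-bromonona-6,8-dienal F3. Takai iodo-olefination (CHI3, CrCl2, THF–dioxane) then adds C11 as the E-iodoalkene. The sequence comes back to the route at 20 and also bypasses step 11.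

**Step 11.**
- The Zr–H reagent may add to or reduce the bromodiene in competition with the alkyne.
- Iodine may isomerise the diene.

The fallback sets out from 17 (generated from 16 as in step 10) and keeps bromine out of the molecule until all hydride chemistry is over. Compound 17 is coupled with commercial (E)-(2-bromovinyl)trimethylsilane (C[Si](C)(C)/C=C/Br) under Pd(PPh3)4/ZnBr2 to give [(1E,3E)-deca-1,3-dien-9-yn-1-yl]trimethylsilane F4. Hydrozirconation, which now meets no carbon–halogen bond, gives the silyltrienylzirconocene chloride F5. Iodinolysis gives [(1E,3E,9E)-10-iododeca-1,3,9-trien-1-yl]trimethylsilane F6. Ipso-bromodesilylation with NBS in MeCN at 0 °C in the dark, through a β-silyl-stabilised cation, comes back to the route at 20.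

**Step 12.**
- Discrimination between C–I and C–Br in the oxidative addition may erode.
- The alkyne may dimerise oxidatively at copper.
- The polyene may isomerise under amine and palladium.

The fallback sets out from 13 and reverses the polarity of the C10–C11 bond formation. NIS with AgNO3 (cat.) in acetone gives methyl 4-[(2R,5S)-5-(iodoethynyl)oxolan-2-yl]butanoate F7. This is coupled with alkenylzirconocene 19, taken from 18 before iodinolysis, under Pd(PPh3)4/ZnBr2 in a Negishi alkenyl–alkynyl coupling. The C(sp)–I bond is much more reactive than the dienyl bromide, and neither copper nor amine is present. The sequence comes back to the route at 21.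

**Further compounds**

F1 | step 10 | chloro{(1E)-7-[(chlorozirconocenyl)oxy]hept-1-en-1-yl}zirconocene | Cl[Zr](OCCCCC/C=C/[Zr](Cl)(C1C=CC=C1)C1C=CC=C1)(C1C=CC=C1)C1C=CC=C1
F2 | step 10 | (6E,8E)-9-bromonona-6,8-dien-1-ol | OCCCCC/C=C/C=C/Br
F3 | step 10 | (6E,8E)-9-bromonona-6,8-dienal | O=CCCCC/C=C/C=C/Br
F4 | step 11 | [(1E,3E)-deca-1,3-dien-9-yn-1-yl]trimethylsilane | C[Si](C)(C)/C=C/C=C/CCCCC#C
F5 | step 11 | chloro[(1E,7E,9E)-10-(trimethylsilyl)deca-1,7,9-trien-1-yl]zirconocene | C[Si](C)(C)/C=C/C=C/CCCC/C=C/[Zr](Cl)(C1C=CC=C1)C1C=CC=C1
F6 | step 11 | [(1E,3E,9E)-10-iododeca-1,3,9-trien-1-yl]trimethylsilane | C[Si](C)(C)/C=C/C=C/CCCC/C=C/I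
F7 | step 12 | methyl 4-[(2R,5S)-5-(iodoethynyl)oxolan-2-yl]butanoate | COC(=O)CCC[C@@H]1CC[C@@H](C#CI)O1
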